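**Plan**
1. Numbering: ring A is the dibromocatechol ring (C1 bears the bridging CH2, C2 and C3 bear Br, C4 and C5 bear OH, C6 bears H). Ring B is the bromophloroglucinol ring.
2. Cuts, in retrosynthetic order: CH2–ring B (Friedel–Crafts benzylation), C–Br of ring B, C1–CH2 of ring A (phenolate plus glyoxylate), and last the C4–O and C5–O bonds of ring A, which leads back to 1,2-dibromobenzene.
3. Enabling feature: C2(Br), C3(Br), C4(OH) and C5(OH) of ring A form an unbroken row, so both oxygens lie ortho and meta to a bromine-bearing carbon. An arene dioxygenase leaves this pattern on a halobenzene, whereas direct halogenation of catechol fills its 4- and 5-positions.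
4. Forward: no ring is constructed, because both benzene rings are bought. Ring A is dearomatised by enzymatic cis-dihydroxylation, rearomatised to 3,4-dibromocatechol, extended by one carbon para to C4–OH (mandelic acid, aldehyde, benzyl alcohol) and then joined to the separately brominated ring B.
5. Stereochemistry: the target is achiral. The two carbinol centres set by the enzyme in step 1 vanish in step 2, and the racemic carbinol of step 3 vanishes in step 4, so only regiochemistry is carried through and no protecting group is needed.

Key step: step 1

**Step 1**
Reactants: 1 1,2-dibromobenzene
Product: 2 (1S,2S)-3,4-dibromocyclohexa-3,5-diene-1,2-diol (cis-diol)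
Conditions: E. coli JM109 (pDTG601) whole cells (toluene dioxygenase TodC1C2BA, IPTG-induced), glucose feed, air/O2, mineral salts medium, pH 7.0, 30–35 °C, 1 fed neat in portions; cells spun off, broth brought to pH 8.5, base-washed EtOAc
Reagents that add atoms: dioxygen, O=O
Why: The Rieske non-heme iron oxygenase, charged with two electrons from NADH through its reductase and ferredoxin, binds O2 at the mononuclear iron and passes both oxygen atoms to the same face of the C3=C4 bond of 1, so the C4–O and C5–O bonds of ring A form suprafacially and a cyclohexadiene cis-diol is left. The closest known reaction type is the whole-cell toluene dioxygenase cis-dihydroxylation of bromobenzene and of ortho-dihalobenzenes, the class to which 1 belongs. No ring is closed. Both carbinol centres are fixed by the enzyme pocket, which should hold the halogen-bearing edge as it does in bromobenzene and so give the (1S,2S) diol, although the configuration does not matter because step 2 removes both centres. The selectivity needed is attack at the bond next to a C–Br carbon rather than at the remote C4=C5 bond: a bromine serves as the anchoring substituent that steers oxygenation ortho,meta to itself, and the twofold symmetry of 1 makes the two such bonds (C3=C4 and C5=C6) equivalent, so one constitutional isomer is expected. Extraction at slightly basic pH keeps the diol from losing water to a dibromophenol.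

**Step 2**
Reactants: 2 (1S,2S)-3,4-dibromocyclohexa-3,5-diene-1,2-diol
Product: 3 3,4-dibromobenzene-1,2-diol (3,4-dibromocatechol)
Conditions: resting cells of E. coli JM109 (pDTG602) (cis-dihydrodiol dehydrogenase TodD, NAD+ recycled by respiration), phosphate buffer pH 7.0, air, 30 °C; then pH 4, EtOAc
Reagents that add atoms: none
Why: This is an enzymatic alcohol dehydrogenation with aromatisation, in which the NAD+-dependent dehydrogenase that follows the dioxygenase in the toluene pathway (relatives of it process the 3,4-dichloro analogue in chlorobenzene degraders) removes two hydrogens from the diol unit, the gain of aromaticity makes the step irreversible, the neutral medium avoids dehydration to a phenol, the C–Br bonds stay untouched and both stereocentres disappear.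

**Step 3**
Reactants: 3 3,4-dibromobenzene-1,2-diol; 4 glyoxylic acid
Product: 5 rac-2-(2,3-dibromo-4,5-dihydroxyphenyl)-2-hydroxyacetic acid (2,3-dibromo-4,5-dihydroxymandelic acid)
Conditions: 4 (50 % aq., 1.2 equiv), NaOH (2.1 equiv), H2O, N2, 35–45 °C; then HCl to pH 2, EtOAc
Reagents that add atoms: none
Why: This is the base-mediated hydroxyalkylation of a phenolate with glyoxylate (the mandelic acid stage of the catechol-to-protocatechualdehyde process), and since the hydroxyl flanked by bromine (C4–OH) is the more acidic and its phenolate has only the para carbon free, bond formation is steered to C1 of ring A rather than to C6, while the new carbinol centre forms as a racemate and is destroyed in step 4.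

**Step 4**
Reactants: 5 rac-2,3-dibromo-4,5-dihydroxymandelic acid
Product: 6 2,3-dibromo-4,5-dihydroxybenzaldehyde
Conditions: FeCl3 (2.2 equiv), 0.5 M aq. HCl, N2, 80 °C
Reagents that add atoms: none
Why: This is the oxidative decarboxylation of a 4-hydroxymandelic acid by a one-electron oxidant, in which two equivalents of trivalent iron oxidise the hydroxylated ring, CO2 leaves from the benzylic carbon and the aldehyde results, which with its formyl group and two bromines is harder to oxidise than 5, while the acidic medium rules out displacement of the aryl bromides by hydroxide.

**Step 5**
Reactants: 6 2,3-dibromo-4,5-dihydroxybenzaldehyde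
Product: 7 3,4-dibromo-5-(hydroxymethyl)benzene-1,2-diol (2,3-dibromo-4,5-dihydroxybenzyl alcohol, lanosol)
Conditions: NaBH4 (1.5 equiv), THF–H2O, 0 °C to rt; cold aq. NH4Cl to pH 6, EtOAc; used promptly
Reagents that add atoms: none
Why: This is a borohydride reduction of an aromatic aldehyde, which leaves aryl bromides and phenols alone, and the cold, nearly neutral, alcohol-free work-up releases the catechol from borate without solvolysing the labile para-hydroxybenzyl alcohol.

**Step 6**
Reactants: 8 phloroglucinol (benzene-1,3,5-triol)
Product: 9 2-bromobenzene-1,3,5-triol (2-bromophloroglucinol)
Conditions: NBS (0.95 equiv, slow addition), MeCN, −30 °C to 0 °C, dark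
Reagents that add atoms: N-bromosuccinimide, O=C1CCC(=O)N1Br
Why: This is an electrophilic aromatic bromination at one of three equivalent carbons, and in an aprotic medium, where no phenolate pathway operates, the first bromine lowers the reactivity of the ring, so a slight deficit of reagent added slowly in the cold should stop at the monobromide.

**Step 7**
Reactants: 7 2,3-dibromo-4,5-dihydroxybenzyl alcohol; 9 2-bromobenzene-1,3,5-triol
Product: 11 vidalol A (2-bromo-4-(2,3-dibromo-4,5-dihydroxybenzyl)benzene-1,3,5-triol), via para-quinone methide 10 (not isolated)
Conditions: 9 (3 equiv), p-TsOH·H2O (10 mol %), 1,4-dioxane, Ar, 40 °C, 7 added slowly by syringe pump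
Reagents that add atoms: none
Why: This is an acid-catalysed Friedel–Crafts benzylation of the type used to trap para-hydroxybenzylic cations with phloroglucinol, in which the C4–OH para to the CH2OH lets 7 lose water under mild acid to 10, the two free carbons of 9 are equivalent and are the most nucleophilic sites present so that C-attack gives one constitution, and excess 9 with slow addition of 7 holds back a second benzylation and self-condensation.

**Compound list**
1 | 1,2-dibromobenzene | Brc1ccccc1Br | starting material
2 | (1S,2S)-3,4-dibromocyclohexa-3,5-diene-1,2-diol | O[C@H]1C=CC(Br)=C(Br)[C@H]1O | intermediate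
3 | 3,4-dibromobenzene-1,2-diol | Oc1ccc(Br)c(Br)c1O | intermediate
4 | glyoxylic acid | O=CC(=O)O | starting material
5 | rac-2-(2,3-dibromo-4,5-dihydroxyphenyl)-2-hydroxyacetic acid | OC(C(=O)O)c1cc(O)c(O)c(Br)c1Br | intermediate
6 | 2,3-dibromo-4,5-dihydroxybenzaldehyde | O=Cc1cc(O)c(O)c(Br)c1Br | intermediate
7 | 3,4-dibromo-5-(hydroxymethyl)benzene-1,2-diol | OCc1cc(O)c(O)c(Br)c1Br | intermediate
8 | phloroglucinol (benzene-1,3,5-triol) | Oc1cc(O)cc(O)c1 | starting material
9 | 2-bromobenzene-1,3,5-triol | Oc1cc(O)c(Br)c(O)c1 | intermediate
10 | 2,3-dibromo-6-hydroxy-4-methylidenecyclohexa-2,5-dien-1-one (para-quinone methide, not isolated) | C=C1C=C(O)C(=O)C(Br)=C1Br | intermediate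
11 | vidalol A, 2-bromo-4-(2,3-dibromo-4,5-dihydroxybenzyl)benzene-1,3,5-triol | Oc1cc(Cc2c(O)cc(O)c(Br)c2O)c(Br)c(Br)c1O | target

Total steps: 7. Longest linear sequence: 6 (steps 1, 2, 3, 4, 5, 7).

**Steps most likely to fail**

Step 3. The two bromines may slow the attack of the phenolate on glyoxylate so much that disproportionation of the aldehyde and oxidation of the catecholate take over. Part of the attack may also drift to C6 once the second hydroxyl is ionised. The fallback sets out from 3 and returns at 6, replacing steps 3 and 4. The catechol is tied up with CH2Br2 and Cs2CO3 in DMF as 4,5-dibromo-1,3-benzodioxole F1. The five-membered ring keeps both oxygen lone pairs in conjugation, and benzodioxoles are substituted para rather than ortho to oxygen. Rieche formylation (Cl2CHOMe, TiCl4, CH2Cl2, 0 °C) should therefore give 6,7-dibromo-1,3-benzodioxole-5-carbaldehyde F2. BBr3 in CH2Cl2 followed by water then opens the methylene acetal to give 6.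

Step 7. Ring B may be benzylated a second time, the quinone methide may be trapped by a hydroxyl of another molecule of 7, or the acid may cause the ring B bromine to migrate or be lost. The fallback sets out from 7 and 8 and returns at 11, and it makes step 6 unnecessary because the ring B C–Br bond is formed last. Alcohol 7 is condensed under the same mild acid with a fivefold excess of phloroglucinol 8, which is more nucleophilic and carries no labile halogen, to give 2-(2,3-dibromo-4,5-dihydroxybenzyl)benzene-1,3,5-triol F3. One equivalent of NBS in MeCN at −30 °C should then brominate one of the two equivalent free carbons of ring B, which is far more reactive than the deactivated C6–H of ring A.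

Step 4. Electron transfer may degrade the catechol by quinone-type coupling faster than CO2 is lost, or the bromine-depleted ring may resist oxidation so that 5 is not consumed. The fallback sets out from 3 and returns at 7, replacing steps 3 to 5, and it needs no oxidation because the one-carbon unit enters at the alcohol level. It is a Lederer–Manasse hydroxymethylation of the monophenolate of 3 with aqueous formaldehyde (1.0 equiv) and NaOH (1.0 equiv) in water under N2 at 0–20 °C. It relies on the para direction already shown in step 3. It is held in reserve because onward condensation to diarylmethanes is harder to control than with glyoxylate. No compound outside the list arises on this detour (F0).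

**Further compounds**
F1 | step 3 | 4,5-dibromo-1,3-benzodioxole | Brc1ccc2OCOc2c1Br
F2 | step 3 | 6,7-dibromo-1,3-benzodioxole-5-carbaldehyde | O=Cc1cc2OCOc2c(Br)c1Br
F3 | step 7 | 2-(2,3-dibromo-4,5-dihydroxybenzyl)benzene-1,3,5-triol | Oc1cc(Cc2c(O)cc(O)cc2O)c(Br)c(Br)c1O
F0 | step 4 | none | none
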